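**Retrosynthetic overview**

1. The E-stilbene is cut last: Heck coupling of a ring-E aryl triflate with a 4-vinyl-dihydrobenzofuran, then cleavage of ten methyl ethers. Both halves carry the same (2S,3S)-2,3-diaryl-dihydrobenzofuran and come from one 4-bromo-dihydrobenzofuran.
2. The strategy rests on the C7b–C8b bond: two adjacent diarylmethine carbons (C7b with the 4-oxygenated phenyl and ring A, C8b with ring E and benzofuran ring B) inside the seven-membered carbocycle fused to rings A and B and, through C8a, to the left dihydrofuran. This tetra-aryl junction is mapped onto the two α-carbons of an eight-membered cyclic sulfone.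
3. Ramberg–Bäcklund contraction of that sulfone gives the C7b=C8b cycloheptene; syn hydrogenation on the outer face of its locked boat sets C7b and C8b.
4. The sulfone comes from a bis(diarylmethanol) (dichloride, sodium sulfide, oxidation). The diol comes from the dihydrobenzofuran-4-carbaldehyde by ring-A bromination and two aryl–carbonyl additions. The dihydrofuran comes from a rhodium-carbene C–H insertion (sets C8a) and acid epimerisation at C7a.
5. Ring order: dihydrofuran (made once, used for both halves), then the eight-membered sulfur ring, then the seven-membered carbocycle by contraction.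

Key step: step 16

Remarks on the chemistry:
- Locants for the left half: C7a = O–CH(aryl) and C8a = the other dihydrofuran carbon; C7b = CH bearing the 4-oxygenated phenyl; C8b = CH bearing ring E. Ring A is the dimethoxyphenyl ring on C8a, ring B the benzo ring of the benzofuran, ring E the 2-methoxyphenyl ring that later carries the stilbene.
- The ring-E position that later carries the stilbene is brought through the key step as a benzyl ether and not as a halide. A halide would be lost in the hydrogenation that follows the ring contraction; the same hydrogenation frees the phenol for triflation.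
- Assumption: Rh2(S-PTAD)4 is taken to be the catalyst antipode that gives the 3S series in step 6; if the first batch shows 3R, Rh2(R-PTAD)4 is used with no other change.

**Route**

Step 1
Reactants: 1 2-bromo-4,6-dimethoxybenzaldehyde
Product: 2 2-bromo-6-hydroxy-4-methoxybenzaldehyde
Conditions: BCl3 (1.2 equiv), CH2Cl2, −78 → 0 °C; H2O
Reagents that add atoms: none
Why: Chelation-controlled demethylation: BCl3 bound to the aldehyde oxygen should cleave only the methyl ether ortho to the formyl group, leaving the para ether and the bromide.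

Step 2
Reactants: 2 2-bromo-6-hydroxy-4-methoxybenzaldehyde; 3 4-methoxybenzyl chloride
Product: 4 2-bromo-4-methoxy-6-[(4-methoxybenzyl)oxy]benzaldehyde
Conditions: K2CO3, NaI (cat.), DMF, 50 °C
Reagents that add atoms: none
Why: Williamson ether synthesis on the phenoxide; the benzylic CH2 introduced here becomes C7a.

Step 3
Reactants: 4 2-bromo-4-methoxy-6-[(4-methoxybenzyl)oxy]benzaldehyde; 5 3,5-dimethoxyphenylmagnesium chloride
Product: 6 (±)-{2-bromo-4-methoxy-6-[(4-methoxybenzyl)oxy]phenyl}(3,5-dimethoxyphenyl)methanol
Conditions: THF, −40 → 0 °C; H2O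
Reagents that add atoms: none
Why: Grignard 1,2-addition to the aldehyde, which the aryl bromide tolerates at low temperature; the carbinol centre is removed in the next step.

Step 4
Reactants: 6 (±)-diarylmethanol
Product: 7 {2-bromo-4-methoxy-6-[(4-methoxybenzyl)oxy]phenyl}(3,5-dimethoxyphenyl)methanone
Conditions: MnO2 (activated, excess), CH2Cl2, rt
Reagents that add atoms: none
Why: Manganese dioxide oxidation of a doubly benzylic alcohol to the benzophenone.

Step 5
Reactants: 7 diaryl ketone
Product: 8 hydrazone of ketone 7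
Conditions: N2H4·H2O (excess), AcOH (cat.), n-BuOH, 110 °C
Reagents that add atoms: hydrazine, NN
Why: Hydrazone condensation; the 2,6-disubstituted ketone needs excess hydrazine and heat, and the electron-rich aryl bromide should not undergo substitution without a metal catalyst.

Step 6
Reactants: 8 hydrazone
Product: 10 (2R,3S)-4-bromo-3-(3,5-dimethoxyphenyl)-6-methoxy-2-(4-methoxyphenyl)-2,3-dihydro-1-benzofuran (cis), via diaryldiazomethane 9 (not isolated)
Conditions: MnO2, CH2Cl2, 0 °C, filter; Rh2(S-PTAD)4 (1 mol %), CH2Cl2, 0 °C → rt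
Reagents that add atoms: none
Why: Oxidation gives the diaryldiazomethane, whose donor/donor rhodium carbene inserts into the activated p-methoxybenzylic C–H bond through a five-membered transition state (intramolecular carbene C–H insertion); the chiral carboxylate ligands select the carbene face and so set C3 (S), and the concerted insertion places the two aryl groups cis (C2 R).

Step 7
Reactants: 10 cis-dihydrobenzofuran
Product: 11 (2S,3S)-4-bromo-3-(3,5-dimethoxyphenyl)-6-methoxy-2-(4-methoxyphenyl)-2,3-dihydro-1-benzofuran (trans)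
Conditions: CF3CO2H (2 equiv), CH2Cl2, 0 °C → rt
Reagents that add atoms: none
Why: Acid-catalysed epimerisation: reversible ionisation of the C2–O bond to the p-methoxybenzylic cation and re-closure by the phenol should give the more stable trans isomer, inverting C2 to S while C3 is untouched.

Step 8
Reactants: 11 trans-4-bromo-dihydrobenzofuran
Product: 12 (2S,3S)-3-(3,5-dimethoxyphenyl)-4-ethenyl-6-methoxy-2-(4-methoxyphenyl)-2,3-dihydro-1-benzofuran
Conditions: vinylboronic acid pinacol ester, PdCl2(dppf) (5 mol %), K2CO3, dioxane/H2O, 90 °C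
Reagents that add atoms: vinylboronic acid pinacol ester, C=CB1OC(C)(C)C(C)(C)O1
Why: Suzuki–Miyaura vinylation of the aryl bromide; this is the right-hand half and no stereocentre is involved.

Step 9
Reactants: 11 trans-4-bromo-dihydrobenzofuran
Product: 14 (2S,3S)-3-(3,5-dimethoxyphenyl)-6-methoxy-2-(4-methoxyphenyl)-2,3-dihydro-1-benzofuran-4-carbaldehyde, via 4-lithio-dihydrobenzofuran 13 (not isolated)
Conditions: n-BuLi (1.1 equiv), THF, −78 °C; DMF; H2O
Reagents that add atoms: N,N-dimethylformamide, CN(C)C=O
Why: Bromine–lithium exchange and formylation with DMF; at −78 °C exchange should outrun deprotonation at C3, so the dihydrofuran is not opened.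

Step 10
Reactants: 14 dihydrobenzofuran-4-carbaldehyde
Product: 15 (2S,3R)-3-(2-bromo-3,5-dimethoxyphenyl)-6-methoxy-2-(4-methoxyphenyl)-2,3-dihydro-1-benzofuran-4-carbaldehyde
Conditions: NBS (1.0 equiv), CH2Cl2, −20 → 0 °C
Reagents that add atoms: N-bromosuccinimide, O=C1CCC(=O)N1Br
Why: Electrophilic aromatic bromination: the formyl group deactivates ring B, the anisyl ring is less activated, and ring A should react ortho to the benzylic carbon and para to a methoxy group as 5-alkylresorcinol dimethyl ethers do; no stereocentre is touched (the C3 descriptor becomes R only because the brominated ring gains CIP rank).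

Step 11
Reactants: 16 3-bromo-4-methoxyphenol
Product: 17 4-(benzyloxy)-2-bromo-1-methoxybenzene
Conditions: BnBr, K2CO3, acetone, reflux
Reagents that add atoms: benzyl bromide, BrCc1ccccc1
Why: Williamson benzylation; the benzyl ether marks the ring-E carbon that will carry the stilbene.

Step 12
Reactants: 17 4-(benzyloxy)-2-bromo-1-methoxybenzene; 15 bromo aldehyde
Product: 19 [5-(benzyloxy)-2-methoxyphenyl][(2S,3R)-3-(2-bromo-3,5-dimethoxyphenyl)-6-methoxy-2-(4-methoxyphenyl)-2,3-dihydro-1-benzofuran-4-yl]methanol (both carbinol epimers), via aryl Grignard reagent 18 (not isolated)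
Conditions: Mg, THF, 50 °C; then 15, −20 °C → rt; H2O
Reagents that add atoms: none
Why: Grignard formation and 1,2-addition to the aldehyde, which the ring-A bromide survives; the new carbinol carbon is C8b and its configuration is left open because it is erased in step 16.

Step 13
Reactants: 19 bromo carbinol; 20 4-methoxybenzaldehyde
Product: 22 diol with a (4-methoxyphenyl)hydroxymethyl group on ring A and the [5-(benzyloxy)-2-methoxyphenyl]hydroxymethyl group on ring B (epimer mixture at C7b and C8b), via aryllithium alkoxide 21 (not isolated)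
Conditions: n-BuLi (2.2 equiv), THF, −78 °C; then 20; H2O
Reagents that add atoms: none
Why: Deprotonation of the alcohol, bromine–lithium exchange on ring A and 1,2-addition of the aryllithium to the aldehyde create C7b as a carbinol; its configuration is irrelevant.

Step 14
Reactants: 22 diol
Product: 24 eight-membered cyclic sulfide (S bridging C7b and C8b, epimer mixture), via bis-benzhydryl dichloride 23 (not isolated)
Conditions: SOCl2, 2,6-lutidine, CH2Cl2, 0 °C; evaporate; Na2S·9H2O, Bu4NHSO4 (cat.), CH2Cl2/H2O, high dilution, rt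
Reagents that add atoms: sodium sulfide, [Na+].[Na+].[S-2]
Why: Chlorodehydroxylation of both benzhydrols followed by twofold alkylation of sulfide (sulfide synthesis from a dihalide); the two reacting carbons sit ortho,ortho' on the two rings of the C8a diarylmethine and are held close, which should favour the eight-membered ring over oligomers.

Step 15
Reactants: 24 cyclic sulfide
Product: 25 eight-membered cyclic sulfone fused to the trans-dihydrobenzofuran (C7b and C8b undefined)
Conditions: mCPBA (2.5 equiv), NaHCO3, CH2Cl2, 0 °C → rt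
Reagents that add atoms: 3-chloroperbenzoic acid, O=C(OO)c1cccc(Cl)c1
Why: Peracid oxidation of the sulfide through the sulfoxide to the sulfone under buffered conditions that the aryl ethers and the dihydrofuran tolerate.

Step 16
Reactants: 25 eight-membered cyclic sulfone
Product: 28 7b,8b-didehydro seven-membered-ring core with the ring-E benzyl ether, via α-chloro sulfone 26 (not isolated), via episulfone 27 (not isolated)
Conditions: KOH (powdered), CCl4/t-BuOH/H2O, 25 → 50 °C
Reagents that add atoms: none
Why: Hydroxide deprotonates one diarylmethine α-carbon (drawn at C8b), the carbanion is chlorinated by CCl4, the other α-carbanion displaces chloride in a 1,3-fashion to the thiirane 1,1-dioxide, and this loses SO2 cheletropically to give the C7b=C8b alkene (Ramberg–Bäcklund reaction in its in-situ halogenation form). The closest known cases are the conversion of dibenzhydryl sulfone into tetraphenylethylene under these conditions and the contraction of medium-ring sulfones to cycloalkenes. The seven-membered carbocycle is closed by a 3-exo-tet intramolecular alkylation across the sulfur tether followed by ring contraction, so the hindered tetra-aryl C7b–C8b bond is never formed between two molecules. No stereocentre is created: both sulfone epimers converge through the planar carbanions and the ring allows only the cis alkene. The step needs halogenation at the α-carbons only and no attack on the dihydrofuran; the sulfonyl-flanked benzhydrylic hydrogens are far more acidic than H-8a, and each α-carbon has a single hydrogen, so it cannot be halogenated twice.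

Step 17
Reactants: 28 cycloheptene benzyl ether
Product: 29 (7aS,8aS,7bS,8bS) saturated core with a free phenol on ring E
Conditions: H2 (50 bar), Pd(OH)2/C, EtOAc/EtOH, 50 °C
Reagents that add atoms: none
Why: Heterogeneous syn hydrogenation: the fused trans-dihydrofuran locks the cycloheptene boat with H-8a as flagpole and the C7a aryl above the inner face, so both hydrogens should arrive on the outer (hull) face and give H-7b and H-8b cis to each other and trans to H-8a (7bS,8bS); the benzyl ether is hydrogenolysed in the same operation.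

Step 18
Reactants: 29 phenol
Product: 30 ring-E aryl triflate of the saturated core
Conditions: Tf2O, pyridine, CH2Cl2, 0 °C
Reagents that add atoms: trifluoromethanesulfonic anhydride, O=S(=O)(OS(=O)(=O)C(F)(F)F)C(F)(F)F
Why: O-Sulfonylation of the only free phenol gives the electrophile for the coupling.

Step 19
Reactants: 30 aryl triflate; 12 4-vinyl-dihydrobenzofuran
Product: 31 deca-O-methyl ether of the target (E-stilbene)
Conditions: PdCl2(PPh3)2 (10 mol %), LiCl, Et3N, DMF, 100 °C
Reagents that add atoms: none
Why: Mizoroki–Heck reaction under chloride-assisted neutral conditions: the aryl-palladium adds to the terminal carbon of the styrene and syn β-hydride elimination should give the E-stilbene.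

Step 20
Reactants: 31 deca-O-methyl ether
Product: 32 CNP0266373.2 (target)
Conditions: BBr3 (excess), CH2Cl2, −78 → 0 °C; H2O
Reagents that add atoms: none
Why: Lewis-acid cleavage of all ten aryl methyl ethers (BBr3 demethylation) at low temperature; no carbon stereocentre is involved and the trans dihydrofurans are the thermodynamically preferred isomers.

**Compound list**

1 | 2-bromo-4,6-dimethoxybenzaldehyde | COc1cc(OC)c(C=O)c(Br)c1 | starting material
2 | 2-bromo-6-hydroxy-4-methoxybenzaldehyde | COc1cc(O)c(C=O)c(Br)c1 | intermediate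
3 | 4-methoxybenzyl chloride | COc1ccc(CCl)cc1 | starting material
4 | 2-bromo-4-methoxy-6-[(4-methoxybenzyl)oxy]benzaldehyde | COc1ccc(COc2cc(OC)cc(Br)c2C=O)cc1 | intermediate
5 | 3,5-dimethoxyphenylmagnesium chloride | COc1cc(OC)cc([Mg]Cl)c1 | starting material
6 | (±)-{2-bromo-4-methoxy-6-[(4-methoxybenzyl)oxy]phenyl}(3,5-dimethoxyphenyl)methanol | COc1ccc(COc2cc(OC)cc(Br)c2C(O)c2cc(OC)cc(OC)c2)cc1 | intermediate
7 | {2-bromo-4-methoxy-6-[(4-methoxybenzyl)oxy]phenyl}(3,5-dimethoxyphenyl)methanone | COc1ccc(COc2cc(OC)cc(Br)c2C(=O)c2cc(OC)cc(OC)c2)cc1 | intermediate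
8 | hydrazone of ketone 7 | COc1ccc(COc2cc(OC)cc(Br)c2C(=NN)c2cc(OC)cc(OC)c2)cc1 | intermediate
9 | diaryldiazomethane from 8 | COc1ccc(COc2cc(OC)cc(Br)c2C(=[N+]=[N-])c2cc(OC)cc(OC)c2)cc1 | intermediate
10 | (2R,3S)-4-bromo-3-(3,5-dimethoxyphenyl)-6-methoxy-2-(4-methoxyphenyl)-2,3-dihydro-1-benzofuran (cis) | COc1cc(OC)cc([C@H]2c3c(cc(OC)cc3Br)O[C@H]2c2ccc(OC)cc2)c1 | intermediate
11 | (2S,3S)-4-bromo-3-(3,5-dimethoxyphenyl)-6-methoxy-2-(4-methoxyphenyl)-2,3-dihydro-1-benzofuran (trans) | COc1cc(OC)cc([C@H]2c3c(cc(OC)cc3Br)O[C@@H]2c2ccc(OC)cc2)c1 | intermediate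
12 | (2S,3S)-3-(3,5-dimethoxyphenyl)-4-ethenyl-6-methoxy-2-(4-methoxyphenyl)-2,3-dihydro-1-benzofuran | COc1cc(OC)cc([C@H]2c3c(cc(OC)cc3C=C)O[C@@H]2c2ccc(OC)cc2)c1 | intermediate
13 | 4-lithio derivative of 11 | COc1cc(OC)cc([C@H]2c3c(cc(OC)cc3[Li])O[C@@H]2c2ccc(OC)cc2)c1 | intermediate
14 | (2S,3S)-3-(3,5-dimethoxyphenyl)-6-methoxy-2-(4-methoxyphenyl)-2,3-dihydro-1-benzofuran-4-carbaldehyde | COc1cc(OC)cc([C@H]2c3c(cc(OC)cc3C=O)O[C@@H]2c2ccc(OC)cc2)c1 | intermediate
15 | (2S,3R)-3-(2-bromo-3,5-dimethoxyphenyl)-6-methoxy-2-(4-methoxyphenyl)-2,3-dihydro-1-benzofuran-4-carbaldehyde (trans, same spatial arrangement as 14) | COc1cc(OC)c(Br)c(c1)[C@H]1c2c(cc(OC)cc2C=O)O[C@@H]1c1ccc(OC)cc1 | intermediate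
16 | 3-bromo-4-methoxyphenol | COc1ccc(O)cc1Br | starting material
17 | 4-(benzyloxy)-2-bromo-1-methoxybenzene | COc1ccc(OCc2ccccc2)cc1Br | intermediate
18 | [5-(benzyloxy)-2-methoxyphenyl]magnesium bromide | COc1ccc(OCc2ccccc2)cc1[Mg]Br | intermediate
19 | [5-(benzyloxy)-2-methoxyphenyl][(2S,3R)-3-(2-bromo-3,5-dimethoxyphenyl)-6-methoxy-2-(4-methoxyphenyl)-2,3-dihydro-1-benzofuran-4-yl]methanol (carbinol epimers) | COc1cc(OC)c(Br)c(c1)[C@H]1c2c(cc(OC)cc2C(O)c2cc(OCc3ccccc3)ccc2OC)O[C@@H]1c1ccc(OC)cc1 | intermediate
20 | 4-methoxybenzaldehyde | COc1ccc(C=O)cc1 | starting material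
21 | aryllithium lithium alkoxide from 19 | COc1cc(OC)c([Li])c(c1)[C@H]1c2c(cc(OC)cc2C(O[Li])c2cc(OCc3ccccc3)ccc2OC)O[C@@H]1c1ccc(OC)cc1 | intermediate
22 | diol: (2S,3S)-dihydrobenzofuran with a (4-methoxyphenyl)hydroxymethyl group on ring A and a [5-(benzyloxy)-2-methoxyphenyl]hydroxymethyl group at C4 (carbinol epimers) | COc1ccc(cc1)C(O)c1c(OC)cc(OC)cc1[C@H]1c2c(cc(OC)cc2C(O)c2cc(OCc3ccccc3)ccc2OC)O[C@@H]1c1ccc(OC)cc1 | intermediate
23 | bis-benzhydryl dichloride from 22 | COc1ccc(cc1)C(Cl)c1c(OC)cc(OC)cc1[C@H]1c2c(cc(OC)cc2C(Cl)c2cc(OCc3ccccc3)ccc2OC)O[C@@H]1c1ccc(OC)cc1 | intermediate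
24 | eight-membered cyclic sulfide (S between C7b and C8b) | COc1ccc(C2c3c(OC)cc(OC)cc3[C@H]3c4c(cc(OC)cc4C(c4cc(OCc5ccccc5)ccc4OC)S2)O[C@@H]3c2ccc(OC)cc2)cc1 | intermediate
25 | eight-membered cyclic sulfone (key-step precursor) | COc1ccc(C2c3c(OC)cc(OC)cc3[C@H]3c4c(cc(OC)cc4C(c4cc(OCc5ccccc5)ccc4OC)S2(=O)=O)O[C@@H]3c2ccc(OC)cc2)cc1 | intermediate
26 | α-chloro sulfone (chlorine at C8b) | COc1ccc(C2c3c(OC)cc(OC)cc3[C@H]3c4c(cc(OC)cc4C(Cl)(c4cc(OCc5ccccc5)ccc4OC)S2(=O)=O)O[C@@H]3c2ccc(OC)cc2)cc1 | intermediate
27 | episulfone (thiirane 1,1-dioxide across C7b–C8b) | COc1ccc(C23c4c(OC)cc(OC)cc4[C@H]4c5c(cc(OC)cc5C2(c2cc(OCc5ccccc5)ccc2OC)S3(=O)=O)O[C@@H]4c2ccc(OC)cc2)cc1 | intermediate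
28 | 7b,8b-didehydro seven-membered-ring core, ring-E benzyl ether (key-step product) | COc1ccc(cc1)C2=C(c1cc(OCc3ccccc3)ccc1OC)c1cc(OC)cc3c1[C@H](c1cc(OC)cc(OC)c12)[C@@H](c1ccc(OC)cc1)O3 | intermediate
29 | (7aS,8aS,7bS,8bS) saturated core, ring-E phenol | COc1ccc([C@H]2c3c(OC)cc(OC)cc3[C@H]3c4c(cc(OC)cc4[C@H]2c2cc(O)ccc2OC)O[C@@H]3c2ccc(OC)cc2)cc1 | intermediate
30 | (7aS,8aS,7bS,8bS) saturated core, ring-E triflate | COc1ccc([C@H]2c3c(OC)cc(OC)cc3[C@H]3c4c(cc(OC)cc4[C@H]2c2cc(OS(=O)(=O)C(F)(F)F)ccc2OC)O[C@@H]3c2ccc(OC)cc2)cc1 | intermediate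
31 | deca-O-methyl ether of the target | COc1ccc([C@H]2c3c(OC)cc(OC)cc3[C@H]3c4c(cc(OC)cc4[C@H]2c2cc(/C=C/c4cc(OC)cc5c4[C@H](c4cc(OC)cc(OC)c4)[C@@H](c4ccc(OC)cc4)O5)ccc2OC)O[C@@H]3c2ccc(OC)cc2)cc1 | intermediate
32 | CNP0266373.2 (all six stereocentres S, E-stilbene) | Oc1ccc([C@H]2c3c(O)cc(O)cc3[C@H]3c4c(cc(O)cc4[C@H]2c2cc(/C=C/c4cc(O)cc5c4[C@H](c4cc(O)cc(O)c4)[C@@H](c4ccc(O)cc4)O5)ccc2O)O[C@@H]3c2ccc(O)cc2)cc1 | target

**Step count and risks**

Total steps: 20. Longest linear sequence: 18 (steps 1–7, 9, 10, 12–20); steps 8 and 11 are side branches.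

Most likely to fail:

1. Step 17. The tetra-aryl alkene may reach the catalyst surface too slowly. Under forcing conditions the benzylic C7a–O bond of the dihydrofuran may be hydrogenolysed, and adsorption through the inner face would erode facial selectivity. The fallback sets out from 28 and replaces surface hydrogenation by stepwise radical hydrogenation through metal-hydride hydrogen-atom transfer (Mn(dpm)3 cat., PhSiH3, t-BuOOH, i-PrOH, rt). The first hydrogen atom should add to C8b on the hull face and the resulting C7b diarylmethyl radical should be quenched on the same face, giving the saturated benzyl ether F1. Mild hydrogenolysis (H2 1 atm, Pd/C, EtOAc, rt) then removes the benzyl group and the route is rejoined at 29.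

2. Step 16. Both α-carbons may be chlorinated before the 1,3-elimination. The highly stabilised C7b–SO2 bond may ionise with loss of sulfinate. The sequence can also stall earlier if the eight-membered sulfide closure of step 14 gives oligomers. The fallback sets out from diol 22, oxidises both carbinols (MnO2, CH2Cl2) to the diketone F2 and closes the ring by intramolecular McMurry coupling (TiCl4, Zn, pyridine, THF, reflux), a standard route to tetra-aryl alkenes. It comes back to the route at 28.

3. Step 20. Under the Lewis-acid conditions the stilbene may be protonated and cyclise onto the neighbouring dimethoxyphenyl ring, a dihydrofuran may open, or some of the ten ethers may stay. The fallback sets out from 31 and cleaves the methyl ethers by SN2 attack of a thiolate in a basic medium in which the stilbene cannot be protonated (sodium dodecanethiolate, NMP, 130–150 °C). It arrives at 32 directly.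

Further compounds
F1 | step 17 | (7aS,8aS,7bS,8bS) saturated core, ring-E benzyl ether | COc1ccc([C@H]2c3c(OC)cc(OC)cc3[C@H]3c4c(cc(OC)cc4[C@H]2c2cc(OCc5ccccc5)ccc2OC)O[C@@H]3c2ccc(OC)cc2)cc1
F2 | step 16 | diketone from diol 22 (4-methoxybenzoyl on ring A, 5-(benzyloxy)-2-methoxybenzoyl at C4 of the dihydrobenzofuran) | COc1ccc(cc1)C(=O)c1c(OC)cc(OC)cc1[C@H]1c2c(cc(OC)cc2C(=O)c2cc(OCc3ccccc3)ccc2OC)O[C@@H]1c1ccc(OC)cc1
F0 | step 20 | none | none
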